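**Strategy.** The O–C(=O) unit of the α-methylene-γ-butyrolactone ring is taken out as CO2 (germacrane numbering: ketone C1, carbinol C5, lactone carbon C6, ring fusion C7, alkene carbon C11, carbonyl C12). In the last step nickel-catalysed reductive carboxylation of a C11 alkenyl bromide forms C11–C12. The resulting carboxylate opens the adjacent cis-5,6-epoxide at C6 (5-exo, inversion), which closes the trans-fused lactone and releases the free C5 hydroxyl. The step exploits the vicinal C5–OH/C6–O pair on the ten-membered ring next to the lactone. Its precursor is the fully acylated 11-bromo-5,6-epoxy cyclodecanone, assembled by Evans aldol, Z-Wittig, hydroxyl-directed epoxidation and ring-closing metathesis.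

Key step: step 19

Remark 1: germacrane atom labels of the target (C4 = CHCH3, C8 = CH–O-methacryloyl, C10 = C(CH3)OAc, C13 = exocyclic CH2) are used for all intermediates.
Remark 2: compound 1 is taken as commercial. It is otherwise one step from (S)-lactic acid and pivalaldehyde.
Remark 3: the ring alkene of 25 is drawn Z. Either geometry serves, because step 16 removes it.

**Step 1**
Reactants: 1 (2S,5S)-2-tert-butyl-5-methyl-1,3-dioxolan-4-one
Product: 3 (2S,5R)-5-allyl-2-tert-butyl-5-methyl-1,3-dioxolan-4-one, via lithium enolate 2 (not isolated)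
Conditions: LiN(iPr)2, THF, −78 °C; allyl bromide, −78 → −20 °C
Reagents that add atoms: allyl bromide, C=CCBr
Why: Seebach self-regeneration of stereocentres; the planar enolate is alkylated (SN2) on the face anti to the tert-butyl group, so allyl replaces H with retention and sets C10 (R).

**Step 2**
Reactants: 3 (2S,5R)-5-allyl-2-tert-butyl-5-methyl-1,3-dioxolan-4-one
Product: 5 2-[(2S,4R)-2-tert-butyl-4-methyl-5-oxo-1,3-dioxolan-4-yl]acetaldehyde, via secondary ozonide 4 (not isolated)
Conditions: O3, CH2Cl2, −78 °C; Me2S, −78 °C → rt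
Reagents that add atoms: ozone, [O-][O+]=O
Why: Ozonolysis with reductive work-up cleaves the only C=C bond to the C8 aldehyde and touches no stereocentre.

**Step 3**
Reactants: 6 but-3-ynoic acid
Product: 7 3-bromobut-3-enoic acid
Conditions: HBr (33% in AcOH), 0 °C → rt
Reagents that add atoms: hydrogen bromide, Br
Why: Markovnikov hydrobromination of the terminal alkyne places bromine on the internal carbon (future C11); no stereocentre is formed.

**Step 4**
Reactants: 7 3-bromobut-3-enoic acid; 8 (R)-4-benzyloxazolidin-2-one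
Product: 10 (R)-4-benzyl-3-(3-bromobut-3-enoyl)oxazolidin-2-one, via mixed pivalic anhydride 9 (not isolated)
Conditions: tBuCOCl, Et3N, THF, −20 °C; LiCl, 8, −20 °C → rt
Reagents that add atoms: none
Why: N-acylation of the oxazolidinone through the mixed anhydride (LiCl/Et3N variant) needs no strong base and leaves the auxiliary stereocentre untouched.

**Step 5**
Reactants: 10 (R)-4-benzyl-3-(3-bromobut-3-enoyl)oxazolidin-2-one; 5 2-[(2S,4R)-2-tert-butyl-4-methyl-5-oxo-1,3-dioxolan-4-yl]acetaldehyde
Product: 12 (R)-4-benzyl-3-{(2R,3S)-2-(1-bromovinyl)-4-[(2S,4R)-2-tert-butyl-4-methyl-5-oxo-1,3-dioxolan-4-yl]-3-hydroxybutanoyl}oxazolidin-2-one, via boron dienolate 11 (not isolated)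
Conditions: Bu2BOTf, Et3N, CH2Cl2, −78 → 0 °C; 5, −78 → 0 °C; pH 7 buffer, MeOH, 30% H2O2, 0 °C
Reagents that add atoms: none
Why: Evans syn aldol reaction; the (Z)-boron dienolate reacts at its α-carbon through a Zimmerman–Traxler chair on the face away from the benzyl group, which sets C7 and C8 (7R,8S, syn) under auxiliary control.

**Step 6**
Reactants: 12 aldol adduct
Product: 13 C8 triethylsilyl ether of 12
Conditions: Et3SiOTf, 2,6-lutidine, CH2Cl2, −78 → 0 °C
Reagents that add atoms: triethylsilyl triflate, CC[Si](CC)(CC)OS(=O)(=O)C(F)(F)F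
Why: O-silylation blocks retro-aldol cleavage and lactonisation of the C8 hydroxyl onto the dioxolanone; no stereocentre changes.

**Step 7**
Reactants: 13 C8 triethylsilyl ether
Product: 14 (2S,5R)-5-[(2S,3S)-4-bromo-3-(hydroxymethyl)-2-(triethylsilyloxy)pent-4-en-1-yl]-2-tert-butyl-5-methyl-1,3-dioxolan-4-one
Conditions: NaBH4, THF/H2O (4:1), 0 °C → rt
Reagents that add atoms: none
Why: Reductive cleavage of the N-acyl oxazolidinone; the exocyclic imide carbonyl is far more electrophilic than the dioxolanone carbonyl, which is shielded by quaternary C10, and C7 keeps its geometry (only its CIP descriptor changes).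

**Step 8**
Reactants: 14 primary alcohol
Product: 15 (2R,3S)-2-(1-bromovinyl)-4-[(2S,4R)-2-tert-butyl-4-methyl-5-oxo-1,3-dioxolan-4-yl]-3-(triethylsilyloxy)butanal
Conditions: Dess–Martin periodinane, CH2Cl2, 0 °C → rt
Reagents that add atoms: none
Why: Dess–Martin oxidation is base-free, so the C6 aldehyde should form without epimerisation at C7 or migration of the bromoalkene.

**Step 9**
Reactants: 16 (E)-1,4-dibromobut-2-ene
Product: 17 (S)-4-bromo-3-methylbut-1-ene
Conditions: MeMgBr, CuBr·SMe2 (1 mol %), Taniaphos (enantiomer chosen to give the S product), CH2Cl2, −75 °C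
Reagents that add atoms: methylmagnesium bromide, C[Mg]Br
Why: Copper-catalysed asymmetric allylic alkylation (SN2′) of a 1,4-dihalobut-2-ene; the chiral ferrocenyl diphosphine selects the alkene face and sets C4 (S).

**Step 10**
Reactants: 17 (S)-4-bromo-3-methylbut-1-ene
Product: 18 (S)-(2-methylbut-3-en-1-yl)triphenylphosphonium bromide
Conditions: PPh3, MeCN, 85 °C (sealed tube)
Reagents that add atoms: triphenylphosphine, c1ccc(cc1)P(c1ccccc1)c1ccccc1
Why: SN2 quaternisation at the primary carbon leaves C4 untouched.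

**Step 11**
Reactants: 18 (S)-(2-methylbut-3-en-1-yl)triphenylphosphonium bromide; 15 C6 aldehyde
Product: 20 (2S,5R)-5-[(2S,3S,4Z,6S)-3-(1-bromovinyl)-6-methyl-2-(triethylsilyloxy)octa-4,7-dien-1-yl]-2-tert-butyl-5-methyl-1,3-dioxolan-4-one, via phosphorus ylide 19 (not isolated)
Conditions: NaN(SiMe3)2, THF, 0 °C; 15, −78 °C → rt
Reagents that add atoms: none
Why: Wittig olefination with a non-stabilised ylide under lithium-free conditions goes through the kinetic cis-oxaphosphetane to the (Z)-C5=C6 alkene, and fast addition at −78 °C should outrun enolisation at C7.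

**Step 12**
Reactants: 20 Z-triene dioxolanone
Product: 21 (2R,4S,5S,6Z,8S)-5-(1-bromovinyl)-2-hydroxy-N-methoxy-N,2,8-trimethyl-4-(triethylsilyloxy)deca-6,9-dienamide
Conditions: MeNH(OMe)·HCl, iPrMgCl, THF, −20 → 0 °C
Reagents that add atoms: N,O-dimethylhydroxylamine hydrochloride, CNOC.Cl
Why: Aminolysis of the activated acylal ester by the magnesium amide (Weinreb amide synthesis) releases pivalaldehyde and the C10 hydroxyl; C10 is not involved.

**Step 13**
Reactants: 21 Weinreb amide
Product: 23 (4R,6S,7S,8Z,10S)-7-(1-bromovinyl)-4,6-dihydroxy-4,10-dimethyldodeca-1,8,11-trien-3-one, via TES enone 22 (not isolated)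
Conditions: CH2=CHMgBr, THF, −78 → 0 °C; 1 M HCl, THF, rt
Reagents that add atoms: vinylmagnesium bromide, C=C[Mg]Br
Why: Weinreb ketone synthesis; the chelated tetrahedral intermediate prevents over-addition, and the acidic quench protonates the liberated amine before it can add to the enone and hydrolyses the silyl ether in the same flask.

**Step 14**
Reactants: 23 diol enone
Product: 24 (4R,6S,7R)-8-bromo-7-{(2R,3S)-3-[(2S)-but-3-en-2-yl]oxiran-2-yl}-4,6-dihydroxy-4-methylnona-1,8-dien-3-one
Conditions: VO(acac)2 (5 mol %), tBuOOH (decane), CH2Cl2, 0 °C → rt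
Reagents that add atoms: tert-butyl hydroperoxide, CC(C)(C)OO
Why: Hydroxyl-directed vanadium-catalysed epoxidation of a homoallylic alcohol; allylic 1,3-strain in the Z-alkene holds H4 and H7 in the alkene plane, so C8 with its vanadium-bound peroxide lies on one face and the bromovinyl group on the other, oxygen is delivered syn to C8 and sets C5 (S) and C6 (R) in one event, and the enone, the bromoalkene and the remote vinyl group stay untouched.

**Step 15**
Reactants: 24 epoxy diene
Product: 25 (2Z,4S,5S,6R,7R,8S,10R)-7-(1-bromovinyl)-5,6-epoxy-8,10-dihydroxy-4,10-dimethylcyclodec-2-en-1-one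
Conditions: second-generation Hoveyda–Grubbs catalyst (10 mol %), toluene (1 mM), 80 °C
Reagents that add atoms: none
Why: Ring-closing metathesis of the C3 vinyl group with the vinyl ketone; the cis-epoxide and quaternary C10 bend the chain, the 2-bromoalkene is inert to the ruthenium alkylidene, high dilution holds back oligomers, and no stereocentre is touched.

**Step 16**
Reactants: 25 cyclodecenone
Product: 26 (4S,5S,6R,7R,8S,10R)-7-(1-bromovinyl)-5,6-epoxy-8,10-dihydroxy-4,10-dimethylcyclodecan-1-one
Conditions: [(Ph3P)CuH]6, wet toluene, rt; sat. aq. NH4Cl, air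
Reagents that add atoms: none
Why: Copper hydride conjugate reduction is selective for the enone and leaves the epoxide, the alkenyl bromide and all stereocentres alone.

**Step 17**
Reactants: 26 diol ketone
Product: 27 C8 methacrylate of 26
Conditions: methacrylic anhydride, Et3N, DMAP (cat.), CH2Cl2, 0 °C → rt
Reagents that add atoms: methacrylic anhydride, C=C(C)C(=O)OC(=O)C(C)=C
Why: DMAP-catalysed acylation takes the secondary C8 hydroxyl much faster than the tertiary C10 hydroxyl, with retention at C8.

**Step 18**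
Reactants: 27 C8 methacrylate
Product: 28 (4S,5S,6R,7R,8S,10R)-10-acetoxy-7-(1-bromovinyl)-5,6-epoxy-4,10-dimethyl-1-oxocyclodecan-8-yl methacrylate
Conditions: Ac2O, DMAP, Et3N, CH2Cl2, 40 °C
Reagents that add atoms: acetic anhydride, CC(=O)OC(C)=O
Why: Forced DMAP-catalysed acetylation of the remaining tertiary α-ketol hydroxyl occurs at oxygen, so C10 is retained.

**Step 19**
Reactants: 28 bromo epoxy diester
Product: 30 lychnostatin 1, via epoxy acrylic acid 29 (not isolated)
Conditions: NiBr2(bpy) (10 mol %), Mn powder, Et4NI (10 mol %), CO2 (1 atm), DMF, 25 → 45 °C; 10% aq. citric acid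
Reagents that add atoms: carbon dioxide, O=C=O
Why: Proposed new method: zerovalent nickel, regenerated by manganese, inserts into the C11–Br bond, the alkenylnickel is reduced to the monovalent state and adds to CO2 (C11–C12), and the divalent manganese carboxylate so formed attacks the metal-activated epoxide at C6 anti to the epoxide oxygen (O–C6), the C5 alkoxide being buffered as its carbonate under CO2 until the acidic work-up. The closest known reaction types are the nickel- or cobalt-catalysed reductive carboxylation of alkenyl halides and triflates with CO2 and Mn, and the lactonisation of γ,δ-epoxy carboxylates; their union in one flask on an epoxy alkenyl bromide has not been shown. The only ring closed is the five-membered lactone, by 5-exo-tet opening, while 6-endo attack at C5 to the δ-lactone is stereoelectronically disfavoured. C6 is the only stereocentre that changes, being inverted from the 6R epoxide carbon to the 6S lactone carbon by the SN2 course, while C5 keeps its oxygen and C7, which holds the carboxylate on the face opposite to the epoxide oxygen, dictates the trans ring fusion. The step needs chemoselectivity for C–Br over the methacrylate, the α-acetoxy ketone and the epoxide, which rests on fast oxidative addition to the unhindered 1,1-disubstituted alkenyl bromide at room temperature and on the mild reductant. It also needs the carboxylate rather than halide to open the epoxide, which the intramolecular five-membered transition state secures.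

**Compound list**
1 | (2S,5S)-2-tert-butyl-5-methyl-1,3-dioxolan-4-one | C[C@@H]1O[C@H](C(C)(C)C)OC1=O | starting material
2 | lithium (2S)-2-tert-butyl-5-methyl-1,3-dioxol-4-olate | CC1=C([O-])O[C@@H](C(C)(C)C)O1.[Li+] | intermediate
3 | (2S,5R)-5-allyl-2-tert-butyl-5-methyl-1,3-dioxolan-4-one | C[C@]1(CC=C)O[C@H](C(C)(C)C)OC1=O | intermediate
4 | secondary ozonide (1,2,4-trioxolane) of 3, mixture at the ozonide carbon | C[C@]1(CC2OCOO2)O[C@H](C(C)(C)C)OC1=O | intermediate
5 | 2-[(2S,4R)-2-tert-butyl-4-methyl-5-oxo-1,3-dioxolan-4-yl]acetaldehyde | C[C@]1(CC=O)O[C@H](C(C)(C)C)OC1=O | intermediate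
6 | but-3-ynoic acid | C#CCC(=O)O | starting material
7 | 3-bromobut-3-enoic acid | C=C(Br)CC(=O)O | intermediate
8 | (R)-4-benzyloxazolidin-2-one | O=C1N[C@H](Cc2ccccc2)CO1 | starting material
9 | 3-bromobut-3-enoic pivalic anhydride | C=C(Br)CC(=O)OC(=O)C(C)(C)C | intermediate
10 | (R)-4-benzyl-3-(3-bromobut-3-enoyl)oxazolidin-2-one | C=C(Br)CC(=O)N1[C@H](Cc2ccccc2)COC1=O | intermediate
11 | (Z)-dibutylboron dienolate of 10 | C=C(Br)/C=C(\OB(CCCC)CCCC)N1[C@H](Cc2ccccc2)COC1=O | intermediate
12 | syn aldol adduct (7R,8S,10R; acetal S; auxiliary R) | C=C(Br)[C@H]([C@@H](O)C[C@@]1(C)O[C@H](C(C)(C)C)OC1=O)C(=O)N1[C@H](Cc2ccccc2)COC1=O | intermediate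
13 | C8 triethylsilyl ether of 12 | C=C(Br)[C@H]([C@@H](O[Si](CC)(CC)CC)C[C@@]1(C)O[C@H](C(C)(C)C)OC1=O)C(=O)N1[C@H](Cc2ccccc2)COC1=O | intermediate
14 | C6 primary alcohol (7S,8S,10R) | C=C(Br)[C@H]([C@@H](O[Si](CC)(CC)CC)C[C@@]1(C)O[C@H](C(C)(C)C)OC1=O)CO | intermediate
15 | C6 aldehyde (7R,8S,10R) | C=C(Br)[C@H]([C@@H](O[Si](CC)(CC)CC)C[C@@]1(C)O[C@H](C(C)(C)C)OC1=O)C=O | intermediate
16 | (E)-1,4-dibromobut-2-ene | BrC/C=C/CBr | starting material
17 | (S)-4-bromo-3-methylbut-1-ene | C=C[C@H](C)CBr | intermediate
18 | (S)-(2-methylbut-3-en-1-yl)triphenylphosphonium bromide | C=C[C@H](C)C[P+](c1ccccc1)(c1ccccc1)c1ccccc1.[Br-] | intermediate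
19 | (S)-(2-methylbut-3-en-1-ylidene)triphenylphosphorane | C=C[C@H](C)C=P(c1ccccc1)(c1ccccc1)c1ccccc1 | intermediate
20 | Z-triene dioxolanone (4S,5Z,7S,8S,10R) | C=C(Br)[C@H]([C@@H](O[Si](CC)(CC)CC)C[C@@]1(C)O[C@H](C(C)(C)C)OC1=O)/C=C\[C@@H](C)C=C | intermediate
21 | C1 Weinreb amide, free C10 hydroxyl | C=C(Br)[C@H]([C@@H](O[Si](CC)(CC)CC)C[C@@](C)(O)C(=O)N(C)OC)/C=C\[C@@H](C)C=C | intermediate
22 | TES enone (C8 silyl ether of 23) | C=C(Br)[C@H]([C@@H](O[Si](CC)(CC)CC)C[C@@](C)(O)C(=O)C=C)/C=C\[C@@H](C)C=C | intermediate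
23 | diol enone (4S,5Z,7S,8S,10R) | C=C(Br)[C@H]([C@@H](O)C[C@@](C)(O)C(=O)C=C)/C=C\[C@@H](C)C=C | intermediate
24 | cis-5,6-epoxy diene (4S,5S,6R,7R,8S,10R) | C=C(Br)[C@H]([C@@H](O)C[C@@](C)(O)C(=O)C=C)[C@H]1O[C@H]1[C@@H](C)C=C | intermediate
25 | epoxy cyclodec-2-enone | O[C@H]1C[C@@](C)(O)C(=O)/C=C\[C@H](C)[C@@H]2O[C@@H]2[C@@H]1C(Br)=C | intermediate
26 | epoxy cyclodecanone diol | O[C@H]1C[C@@](C)(O)C(=O)CC[C@H](C)[C@@H]2O[C@@H]2[C@@H]1C(Br)=C | intermediate
27 | C8 methacrylate | C=C(C)C(=O)O[C@H]1C[C@@](C)(O)C(=O)CC[C@H](C)[C@@H]2O[C@@H]2[C@@H]1C(Br)=C | intermediate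
28 | C8 methacrylate C10 acetate (precursor of the key step) | C=C(C)C(=O)O[C@H]1C[C@@](C)(OC(C)=O)C(=O)CC[C@H](C)[C@@H]2O[C@@H]2[C@@H]1C(Br)=C | intermediate
29 | C12 carboxylic acid (in the flask its divalent manganese salt) | C=C(C)C(=O)O[C@H]1C[C@@](C)(OC(C)=O)C(=O)CC[C@H](C)[C@@H]2O[C@@H]2[C@@H]1C(=C)C(=O)O | intermediate
30 | lychnostatin 1 (4S,5S,6S,7R,8S,10R) | C=C(C)C(=O)O[C@H]1C[C@@](C)(OC(C)=O)C(=O)CC[C@H](C)[C@H](O)[C@H]2OC(=O)C(=C)[C@@H]21 | target

Total step count: 19. Longest linear sequence: 15 (steps 1, 2, 5–8, 11–19).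

**Steps most likely to fail**

**Step 19.** Possible failure processes:
- reductive coupling of the alkenylnickel with the methacrylate
- protodebromination
- halide opening of the epoxide before the carboxylate is formed

The fallback uses known chemistry and sets out from 28. Carbonylation with Pd(PPh3)4, CO (1 atm), 2-(trimethylsilyl)ethanol and Et3N in DMF should give the 2-(trimethylsilyl)ethyl acrylate F1. Tris(dimethylamino)sulfonium difluorotrimethylsilicate then frees the carboxylate. This rejoins the route at 29, which closes to 30, if necessary with catalytic camphorsulfonic acid.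

**Step 15.** Possible failure processes:
- intermolecular metathesis to oligomers outruns closure of the strained ten-membered ring
- the catalyst is held by the hydroxy ketone

The fallback sets out from 24. tBu2Si(OTf)2 and 2,6-lutidine tie the syn-1,3-diol into a temporary six-membered ring, the cyclic di-tert-butylsilylene F2, which turns both chain ends to the same side. Metathesis should then give the bicyclic enone F3, and [(Ph3P)CuH]6 the saturated ketone F4. HF·pyridine removes the silylene and rejoins the route at 26.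

**Step 14.** Possible failure processes:
- poor facial selectivity, because the C9 chain must sit axial in the vanadium-bound transition state
- competing oxidation of the α-ketol

The fallback is the halohydrin route and sets out from 22, isolated by quenching step 13 with aqueous NH4Cl. With C8 silylated, the alkene face syn to C8 is the hindered one. N-bromosuccinimide in aqueous dimethoxyethane should put bromine on the open face, with water entering anti. This gives the 6-bromo-5-ol F5 and the 5-bromo-6-ol F6. Both close with K2CO3 in acetone (SN2) to the same silylated cis-epoxide F7, whose oxygen lies on the face opposite to the one bromine attacked. HF·pyridine rejoins the route at 24.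

**Further compounds**
F1 | step 19 | 2-(trimethylsilyl)ethyl ester of acid 29 | C=C(C)C(=O)O[C@H]1C[C@@](C)(OC(C)=O)C(=O)CC[C@H](C)[C@@H]2O[C@@H]2[C@@H]1C(=C)C(=O)OCC[Si](C)(C)C
F2 | step 15 | C8,C10-O-di-tert-butylsilylene of 24 | C=C(Br)[C@H]([C@@H]1C[C@](C)(C(=O)C=C)O[Si](C(C)(C)C)(C(C)(C)C)O1)[C@H]1O[C@H]1[C@@H](C)C=C
F3 | step 15 | C8,C10-O-di-tert-butylsilylene of 25 | CC(C)(C)[Si]1(C(C)(C)C)O[C@H]2C[C@@](C)(O1)C(=O)/C=C\[C@H](C)[C@@H]1O[C@@H]1[C@@H]2C(Br)=C
F4 | step 15 | C8,C10-O-di-tert-butylsilylene of 26 | CC(C)(C)[Si]1(C(C)(C)C)O[C@H]2C[C@@](C)(O1)C(=O)CC[C@H](C)[C@@H]1O[C@@H]1[C@@H]2C(Br)=C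
F5 | step 14 | (5S,6S)-6-bromo-5-hydroxy bromohydrin of 22 | C=C(Br)[C@H]([C@@H](O[Si](CC)(CC)CC)C[C@@](C)(O)C(=O)C=C)[C@H](Br)[C@@H](O)[C@@H](C)C=C
F6 | step 14 | (5R,6R)-5-bromo-6-hydroxy bromohydrin of 22 | C=C(Br)[C@H]([C@@H](O[Si](CC)(CC)CC)C[C@@](C)(O)C(=O)C=C)[C@@H](O)[C@H](Br)[C@@H](C)C=C
F7 | step 14 | C8 triethylsilyl ether of 24 | C=C(Br)[C@H]([C@@H](O[Si](CC)(CC)CC)C[C@@](C)(O)C(=O)C=C)[C@H]1O[C@H]1[C@@H](C)C=C
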